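**Retrosynthetic overview**
1. Hansfordiol E (18) <= benzodioxinone 16 by saponification with loss of acetone and CO2. The carboxyl carbon and the acetonide are temporary activating groups.
2. 16 <= diketo-dioxinone 12 + iodo alcohol 7. Terminal alkylation of the trianion of 12 makes the benzylic C1'-C2' bond, and the same flask closes the benzene ring by a C2-to-C7 aldol condensation (polyketide numbers).
3. Enabling feature: the benzene ring carries O, O and the chain on alternate ring positions 1, 3 and 5, the imprint of a folded tetraketide. Ring carbon 5 (polyketide C7) is therefore a latent ketone, and the benzylic carbon C1' is its acidic alpha-methyl group, the most basic site of the polyanion.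
4. 7 <= Z-selective cross metathesis at C8'=C9' of (S)-dec-9-en-2-ol 4 and 8-bromooct-1-ene 5. 4 <= (S)-propylene oxide 1 (source of C16'). 12 <= two Claisen acylations of dioxinone 8.
5. Ring order: the 1,3-dioxin-4-one ring is bought with 8, the benzene ring is formed in step 6, and the dioxinone ring is cleaved in step 7.

Key step: step 6

Remark on locants: C1' to C17' count the side chain from the benzylic carbon. C1 to C8 in 12-16 are polyketide numbers: C1 = lactone C=O, C2 = dioxinone C5-H, C3 = dioxinone C6, then C4H2, C5=O, C6H2, C7=O, C8H3 = C1'.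
Remark on the chemistry: the SMILES is read as (S) at C16' and (Z) at C8'=C9'. LDA and LiHMDS are taken as bought solutions.

**Step 1**
Reactants: 1 (S)-propylene oxide [(S)-2-methyloxirane]; 2 7-bromohept-1-ene
Product: 4 (S)-dec-9-en-2-ol, via hept-6-enylmagnesium bromide 3 (not isolated)
Conditions: 2 (1.3 equiv), Mg, THF, 40 °C; then CuI (10 mol %), 1, THF, −40 → 0 °C; aq NH4Cl
Reagents that add atoms: none
Why: Copper-catalysed Grignard opening of a terminal epoxide proceeds by SN2 attack at the unsubstituted CH2, so the C-O bond of the stereocentre is untouched and the (S) configuration of 1 becomes that of C16'.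

**Step 2**
Reactants: 4 (S)-dec-9-en-2-ol; 5 8-bromooct-1-ene
Product: 6 (2S,9Z)-16-bromohexadec-9-en-2-ol
Conditions: 5 (3 equiv), cyclometalated Ru-NHC nitrato catalyst (Z-selective, commercial, 2 mol %), THF, 40 °C, static vacuum (removal of ethene)
Reagents that add atoms: none
Why: Z-selective olefin cross metathesis of two unhindered terminal alkenes, in which the chelated NHC forces a side-bound metallacyclobutane with both substituents pointing away from the N-aryl group and so sets C8'=C9' cis under kinetic control, while the excess of 5 and the removal of ethene favour the cross product and the free OH and C-Br groups are tolerated.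

**Step 3**
Reactants: 6 (2S,9Z)-16-bromohexadec-9-en-2-ol
Product: 7 (2S,9Z)-16-iodohexadec-9-en-2-ol
Conditions: NaI (4 equiv), acetone, reflux, dark
Reagents that add atoms: sodium iodide, [Na+].[I-]
Why: Finkelstein halide exchange (SN2 at the primary carbon, driven by precipitation of NaBr) should give the more reactive iodide needed for alkylation below −20 °C and touches neither the carbinol nor, in the dark, the Z-alkene.

**Step 4**
Reactants: 8 2,2,6-trimethyl-4H-1,3-dioxin-4-one
Product: 10 2,2-dimethyl-6-(2-oxopropyl)-4H-1,3-dioxin-4-one, via lithium dienolate 9 (not isolated)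
Conditions: 8 (2.0 equiv), LiHMDS (2.0 equiv), THF, −78 °C; AcCl (1.0 equiv), −78 → −20 °C; 1 M HCl
Reagents that add atoms: acetyl chloride, CC(=O)Cl
Why: Vinylogous Claisen acylation, in which the extended lithium dienolate 9 is C-acylated by the acid chloride at its gamma-carbon and the second equivalent of 9 absorbs the acidic proton of the product so that double acylation is avoided.

**Step 5**
Reactants: 10 2,2-dimethyl-6-(2-oxopropyl)-4H-1,3-dioxin-4-one
Product: 12 6-(2,4-dioxopentyl)-2,2-dimethyl-4H-1,3-dioxin-4-one, via dilithio keto-dioxinone 11 (not isolated)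
Conditions: LDA (2.3 equiv), THF, −78 → −40 °C; MeC(O)N(OMe)Me (1.1 equiv), −78 → −10 °C; cold 1 M HCl; used after short filtration
Reagents that add atoms: N-methoxy-N-methylacetamide, CC(=O)N(C)OC
Why: Claisen-type acylation of a 1,3-dianion, which reacts at its last-formed terminal carbanion, by an N-methoxy-N-methyl amide whose chelated tetrahedral adduct survives until the cold acidic quench, so that over-addition and base-induced aromatisation of 12 are avoided.

**Step 6**
Reactants: 12 6-(2,4-dioxopentyl)-2,2-dimethyl-4H-1,3-dioxin-4-one; 7 (2S,9Z)-16-iodohexadec-9-en-2-ol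
Product: 16 7-hydroxy-5-[(8Z,16S)-16-hydroxyheptadec-8-en-1-yl]-2,2-dimethyl-4H-1,3-benzodioxin-4-one, via trilithio diketo-dioxinone 13 (not isolated), via lithium alkoxide 14 (not isolated), via alkylated diketo-dioxinone 15 (not isolated)
Conditions: 12 (1.5 equiv) added to LDA (4.6 equiv), THF, −78 → −30 °C; 14 [from 7 (1.0 equiv), LDA (1.0 equiv), THF, −78 °C], DMPU, −78 → −20 °C; AcOH, then Et3N, −78 → 23 °C
Reagents that add atoms: none
Why: Proposed new method: LDA removes C4-H, C6-H and last a C8 methyl proton of 12 to give the fully conjugated trianion 13, whose last-formed and most basic carbon C8 displaces iodide from 14 (SN2, forming C1'-C2'); after buffering with AcOH/Et3N the gamma-deprotonated dioxinone of 15 adds through its alpha-carbon C2 to the C7 ketone, water leaves by E1cB and the C5 ketone enolises to the phenol of 16. The closest known reaction types are the terminal alkylation of 1,3,5-triketone and 3,5-dioxo ester trianions, the terminal acylation of dianion 11 (step 5) and the amine-induced aromatisation of 6-(2,4-dioxoalkyl)-1,3-dioxin-4-ones to 5-alkyl-7-hydroxybenzodioxinones; new is the third deprotonation of a diketo-dioxinone and the union of both events in one flask. The benzene ring closes in a favoured 6-(enolexo)-exo-trig aldol mode and aromatisation makes the closure irreversible. No stereocentre is formed: C16' travels as its inert lithium alkoxide and the Z-C8'=C9' bond lies far from every charged site. Site selectivity among four nucleophilic carbons and the alkoxide is secured by the graded basicity of 13 (only C8 is flanked by a single acceptor) and by keeping 13 in excess over 14, which suppresses proton transfer and double alkylation. The single cyclisation mode is secured by the acetonide, which ties up the C1 and C3 oxygens, so that pyrone formation and the C6-to-C1 Claisen closure are blocked and C2 is the only activated carbon that can reach a free ketone through a six-membered transition state.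

**Step 7**
Reactants: 16 7-hydroxy-5-[(8Z,16S)-16-hydroxyheptadec-8-en-1-yl]-2,2-dimethyl-4H-1,3-benzodioxin-4-one
Product: 18 Hansfordiol E, 5-[(8Z,16S)-16-hydroxyheptadec-8-en-1-yl]benzene-1,3-diol, via resorcylic acid 17 (not isolated)
Conditions: 5 M aq KOH, 1,4-dioxane, 100 °C, Ar; then 2 M HCl to pH 3, 60 °C
Reagents that add atoms: none
Why: Alkaline saponification of the aryl ester/ketal releases acetone and gives the 6-alkyl-beta-resorcylic acid 17, whose ortho and para hydroxy groups make ipso-protonation easy so that protodecarboxylation should follow on warming at pH 3, conditions under which the isolated Z-alkene and the secondary carbinol are inert.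

**Compound list**
1 | (S)-propylene oxide | C[C@H]1CO1 | starting material
2 | 7-bromohept-1-ene | C=CCCCCCBr | starting material
3 | hept-6-enylmagnesium bromide | C=CCCCCC[Mg]Br | intermediate
4 | (S)-dec-9-en-2-ol | C[C@H](O)CCCCCCC=C | intermediate
5 | 8-bromooct-1-ene | C=CCCCCCCBr | starting material
6 | (2S,9Z)-16-bromohexadec-9-en-2-ol | C[C@H](O)CCCCCC/C=C\CCCCCCBr | intermediate
7 | (2S,9Z)-16-iodohexadec-9-en-2-ol | C[C@H](O)CCCCCC/C=C\CCCCCCI | intermediate
8 | 2,2,6-trimethyl-4H-1,3-dioxin-4-one | CC1=CC(=O)OC(C)(C)O1 | starting material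
9 | lithium dienolate of 8 | [Li+].C=C1C=C([O-])OC(C)(C)O1 | intermediate
10 | 2,2-dimethyl-6-(2-oxopropyl)-4H-1,3-dioxin-4-one | CC(=O)CC1=CC(=O)OC(C)(C)O1 | intermediate
11 | dilithium dianion of 10 | [Li+].[Li+].C=C([O-])C=C1C=C([O-])OC(C)(C)O1 | intermediate
12 | 6-(2,4-dioxopentyl)-2,2-dimethyl-4H-1,3-dioxin-4-one | CC(=O)CC(=O)CC1=CC(=O)OC(C)(C)O1 | intermediate
13 | trilithium trianion of 12 | [Li+].[Li+].[Li+].C=C([O-])C=C([O-])C=C1C=C([O-])OC(C)(C)O1 | intermediate
14 | lithium (2S,9Z)-16-iodohexadec-9-en-2-olate | [Li+].C[C@H]([O-])CCCCCC/C=C\CCCCCCI | intermediate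
15 | 6-[(12Z,20S)-20-hydroxy-2,4-dioxohenicos-12-en-1-yl]-2,2-dimethyl-4H-1,3-dioxin-4-one | C[C@H](O)CCCCCC/C=C\CCCCCCCC(=O)CC(=O)CC1=CC(=O)OC(C)(C)O1 | intermediate
16 | 7-hydroxy-5-[(8Z,16S)-16-hydroxyheptadec-8-en-1-yl]-2,2-dimethyl-4H-1,3-benzodioxin-4-one | C[C@H](O)CCCCCC/C=C\CCCCCCCc1cc(O)cc2OC(C)(C)OC(=O)c12 | intermediate
17 | 2,4-dihydroxy-6-[(8Z,16S)-16-hydroxyheptadec-8-en-1-yl]benzoic acid | C[C@H](O)CCCCCC/C=C\CCCCCCCc1cc(O)cc(O)c1C(=O)O | intermediate
18 | Hansfordiol E, 5-[(8Z,16S)-16-hydroxyheptadec-8-en-1-yl]benzene-1,3-diol | C[C@H](O)CCCCCC/C=C\CCCCCCCc1cc(O)cc(O)c1 | target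

Total step count: 7. Longest linear sequence: 5 steps (1, 2, 3, 6, 7). The second branch (4, 5, 6, 7) has 4 steps.

**Steps most likely to fail**

Step 6. The third deprotonation may stay incomplete. Proton exchange between the alkylated dianion and unreacted trianion may lead to multiple alkylation. The dioxinone dienolate may also fragment on warming before the SN2 step is over.
The fallback uses known chemistry and reverses the order: ring first, bond second. It sets out from 12 and 7.
- Compound 12 alone is aromatised with Et3N in CH2Cl2 to 7-hydroxy-2,2,5-trimethyl-4H-1,3-benzodioxin-4-one F1.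
- The phenol is silylated (TBSCl, imidazole, DMF) to 7-(tert-butyldimethylsilyloxy)-2,2,5-trimethyl-4H-1,3-benzodioxin-4-one F2.
- Lateral (ortho-toluate) lithiation of the C5 methyl group with LDA in THF at −78 °C gives the benzylic lithium compound F3.
- Alkylation of F3 with lithium alkoxide 14 makes the same C1'-C2' bond and gives the silyl ether of 16 F4.
- TBAF in THF removes the silyl group, and the route is rejoined at 16.

Step 2. Homodimerisation of both partners may dominate the product distribution, and secondary metathesis at high conversion may erode the Z geometry.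
The fallback builds the cis alkene by alkyne semihydrogenation. It sets out from 1.
- Hept-1-yne is deprotonated with n-BuLi to lithium hept-1-yn-1-ide F5.
- F5 opens 1 at the CH2 terminus under BF3·OEt2 activation to (S)-dec-4-yn-2-ol F6.
- The alkyne zipper isomerisation (potassium 3-aminopropylamide, 1,3-diaminopropane) moves the triple bond to the chain end and gives (S)-dec-9-yn-2-ol F7, with the carbinol carried as its alkoxide.
- Double deprotonation with n-BuLi (2 equiv, THF/DMPU) gives the dilithium alkoxide acetylide F8.
- F8 is C-alkylated with excess 1,6-dibromohexane to (S)-16-bromohexadec-9-yn-2-ol F9.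
- Lindlar semihydrogenation (H2, Pd/CaCO3/Pb, quinoline) rejoins the route at 6.

Step 5. The product enolate may undergo premature aldol aromatisation during acylation or work-up, and O-acylation or incomplete dianion formation may compete.
The fallback brings in the outer ketone in masked form and releases it under acid, where aromatisation does not start. It sets out from 8.
- Commercial (2-methyl-1,3-dioxolan-2-yl)acetic acid is activated with carbonyldiimidazole to 1-[(2-methyl-1,3-dioxolan-2-yl)acetyl]imidazole F10.
- Dienolate 9 (2 equiv, made as in step 4) is acylated with F10 at its gamma-carbon to 2,2-dimethyl-6-[3-(2-methyl-1,3-dioxolan-2-yl)-2-oxopropyl]-4H-1,3-dioxin-4-one F11.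
- Mild aqueous acid (1 M HCl, THF, 0 → 23 °C) cleaves the dioxolane, and the route is rejoined at 12.

**Further compounds**
F1 | step 6 | 7-hydroxy-2,2,5-trimethyl-4H-1,3-benzodioxin-4-one | Cc1cc(O)cc2OC(C)(C)OC(=O)c12
F2 | step 6 | 7-(tert-butyldimethylsilyloxy)-2,2,5-trimethyl-4H-1,3-benzodioxin-4-one | Cc1cc(O[Si](C)(C)C(C)(C)C)cc2OC(C)(C)OC(=O)c12
F3 | step 6 | benzylic lithium compound of F2 | [Li+].[CH2-]c1cc(O[Si](C)(C)C(C)(C)C)cc2OC(C)(C)OC(=O)c12
F4 | step 6 | 7-(tert-butyldimethylsilyloxy)-5-[(8Z,16S)-16-hydroxyheptadec-8-en-1-yl]-2,2-dimethyl-4H-1,3-benzodioxin-4-one | C[C@H](O)CCCCCC/C=C\CCCCCCCc1cc(O[Si](C)(C)C(C)(C)C)cc2OC(C)(C)OC(=O)c12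
F5 | step 2 | lithium hept-1-yn-1-ide | [Li+].[C-]#CCCCCC
F6 | step 2 | (S)-dec-4-yn-2-ol | C[C@H](O)CC#CCCCCC
F7 | step 2 | (S)-dec-9-yn-2-ol | C[C@H](O)CCCCCCC#C
F8 | step 2 | dilithium alkoxide acetylide of F7 | [Li+].[Li+].C[C@H]([O-])CCCCCCC#[C-]
F9 | step 2 | (S)-16-bromohexadec-9-yn-2-ol | C[C@H](O)CCCCCCC#CCCCCCCBr
F10 | step 5 | 1-[(2-methyl-1,3-dioxolan-2-yl)acetyl]imidazole | CC1(CC(=O)n2ccnc2)OCCO1
F11 | step 5 | 2,2-dimethyl-6-[3-(2-methyl-1,3-dioxolan-2-yl)-2-oxopropyl]-4H-1,3-dioxin-4-one | CC1(CC(=O)CC2=CC(=O)OC(C)(C)O2)OCCO1
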